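(The runs stem from a simulated flask from invented constants; the scatter is artificial.)

Count lifetimes.

| flask | X | Z | G | temperature | remark | time |
|---|---|---|---|---|---|---|
| east | 0.14 M (fed, over 40 min) | 0.10 M | 5 mol% | −25 °C | run made earlier; the fed solution adds 1.0 times the starting volume |  |
| north | 0.22 M (fed, over 40 min) | 0.10 M | 5 mol% | 5 °C | run made earlier; the fed solution adds 1.0 times the starting volume |  |
| delta | 0.10 M (fed, over 40 min) | 0.100 M | 5 mol% |  | at −20 °C throughout; the fed solution adds 1.0 times the starting volume | 40 min |
| eta | 0.10 M (fed, over 40 min) | 0.100 M | 5 mol% |  | at −20 °C until 12 min, from then on at 30 °C; the fed solution adds 1.0 times the starting volume | 40 min |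

- east (time / min: E / %, Q / %): 2.00: 0, 0.5; 6.00: 0.1, 0.1; 12.0: 0.8, 0; 15.0: 1.4, 0; 25.0: 3.3, 0
- north (time / min: E / %, Q / %): 0.667: 0, 0.1; 1.33: 0.1, 0.1; 2.00: 0.3, 0; 4.00: 1.3, 0; 8.00: 1.6, 0.2

(each reading ± 0.3 percentage points)

* which of the two ends with the higher share of E in all that became E or Q ("neither" if they lie within 2 percentage points) (delta / eta / neither)
* share of E in all that became E or Q, delta
* share of E in all that became E or Q, eta

- amounts are per litre of the starting volume; all of the dose is in the solution fed
- the earlier runs were read with a standard deviation of 0.3 percentage points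
- percentages count the whole charge, also what has not yet gone in

1. My own reckoning treats E as a leaky tank, a first-order lag with dc_E/dt = r − c_E/τ, where r is a steady making of E and τ is the lifetime of E against loss to Q. Over a window w, with n = w/τ, the share of E in E plus Q (the selectivity) is then (1 − e^(−n))/n.

2. In the north run, E near 1.6 % yields Q of 0.2 % in the last 4.00 min, which suggests τ of about 32.0 min at 5 °C, but that Q reading is smaller than its scatter of 0.3 percentage points, so this τ is a rough reading.

3. The early rise of E, taken as E/t², reads 15.4 times steeper in north than in east, a ratio from scattered readings of two runs that differ in X charge (0.14 M in east, 0.22 M in north) as well as in temperature, and it serves here as a rough temperature factor. Assuming that the loss of E speeds up alike, a step of 25.0 K multiplies rates by 9.76, so τ is about 312 min at −20 °C and 3.28 min at 30 °C.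

4. The bench habit calls a product stable while the window is short against its lifetime. In delta that holds, with 0.128 lifetimes, fewer than one, and a share near 93.9 %. The habit stops at n near 1, and eta passes that border: the lifetimes of E in its warm window of 28.0 min, 8.54, are more than one, so the share falls to about 11.7 %. My reckoning therefore favours delta.

5. The forecast says delta, with 96 % for delta and 40 % for eta, a higher eta figure than mine, on the ground that “X fed afterwards can only go by the uncatalysed route”.

    X + G ⇌ J (K = 11.0 M⁻¹, k = 0.110 M⁻¹ s⁻¹, Ea = 39.0 kJ mol⁻¹, ΔH = −23.0 kJ mol⁻¹)
    J ⇌ G + E (K = 0.0640 M, k = 0.00580 s⁻¹, Ea = 81.0 kJ mol⁻¹, ΔH = −8.00 kJ mol⁻¹)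
    E → Q (k = 2.80 × 10⁻⁵ s⁻¹, Ea = 79.0 kJ mol⁻¹)
    X + Z → D (k = 0.00750 M⁻¹ s⁻¹, Ea = 38.0 kJ mol⁻¹)
    (constants at −20 °C)

The flask gives delta: delta ends at 97.3 % and eta at 5.70 %, which is 34 points below the forecast. The half-life of E by its loss to Q alone, in eta at its first temperature of −20 °C, is 6.9 h, longer than the asked time of 40 min. Read backwards through the lag, the share of eta corresponds to 17.5 lifetimes in the warm window, against my 8.54.

In the same flask as eta read at 2.5 h, the time since the end of dosing is 33.5 of my warm lifetimes, more than the 8.54 of the window; the X of 12.9 % still standing in eta at 40.0 min can keep the tank fed for a while, but once that inflow stops, E should empty and the share should approach zero. The computed flask gives 0 %, with E at 0 % and Q at 15.5 %.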